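## Analysis of the target

The target 27 is a furanoheliangolide. Its ten-membered carbocycle (C1–C10) is bridged by an oxygen between C3 and C10, which closes a 3(2H)-furanone (ring oxygen, C3, C2, C1, C10) with the ketone at C1 and the enol-ether double bond C2=C3. A Z-configured trisubstituted alkene C4=C5 is conjugated to the furanone, and a trans-fused α-methylene-γ-butyrolactone sits on C7/C8 (C11=C13, carbonyl C12, lactone oxygen on C8). The ring carries four stereocentres: C6 (R, acyloxy), C7 (R) and C8 (S) are contiguous, with H7 and H8 anti and O6 syn to the C11 branch along the C5–C8 chain. C10 (R) is fully substituted (methyl, ring oxygen, C1, C9) and has no neighbouring stereocentre. The C6 ester is (2S,3R)-2,3-dimethyloxirane-2-carboxylate, with cis methyl groups, and is best brought in as the finished acid. The sensitive groups are the α-methylene lactone (Michael acceptor), the vinylogous ester/dienone (base, nucleophiles), the allylic C6 oxygen (ionisation, translactonisation between O6 and O8), the epoxide (acid) and the Z alkene. The hard parts are the closure of a ten-membered ring that holds a Z alkene and a flat furanone, and the quaternary, oxygen-bearing C10. The strategy rests on one feature: C9 is β to the C1 ketone and C8 is a γ-carbinol, a homoaldol relationship. Because C10 lies between the ring oxygen and C1, the atoms C1, C9 and C10 can be held as a siloxycyclopropane fused to the dihydrofuran, and this cyclopropane is opened onto an aldehyde at C8.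

## Retrosynthetic reasoning

**Ester at O6.** The acyl–O6 bond of 27 is cut first, giving alcohol 22 and epoxy acid 25. The epoxide would not survive Lewis acid, hydride or palladium steps, so it is attached last; the forward reaction must acylate a hindered allylic alcohol without base strong enough to harm the methylene lactone.

**Lactone.** In 22 (through its silyl ether 21) the bonds O8–C12 and C11–C12 are cut, so that C12 comes from a carbonylation of the vinyl bromide in 20, trapped by the C8 hydroxyl. A malonate substituent on C7 would be the more obvious carrier of C12. It is not used because its acidic C–H would be silylated and then cyclopropanated in steps 10 and 11, it would bind the Lewis acid of the key step, and it would lactonise with any free C8 hydroxyl. The 1-bromoethenyl group is inert in every step up to 20 and gives the methylene lactone in one operation.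

**C8–C9 (key disconnection).** Cutting C8–C9 in 20 opens the ten-membered ring and leads to aldehyde 19, in which C1, C9 and C10 form a siloxycyclopropane. This cut is chosen because it forms the ring and the lactone carbinol together and lets the quaternary C10 be made earlier, on a flat precursor. The forward step must open C1–C9 (not C9–C10), use C9 and not C2 as the nucleophile, and give the 8S carbinol.

**Aldehyde, cyclopropane, siloxyfuran.** The aldehyde of 19 is released last, by hydride reduction of the N-methoxy-N-methylamide 18, since no oxidative or acidic unmasking would spare the cyclopropane and the dienol ether. In 18 the bonds C9–C10 and C9–C1 are cut, so C9 comes from a zinc carbenoid added to the enol-ether bond of siloxyfuran 17. Compound 17 is the silyl enol ether of furanone 16, so the C10 configuration of 16 does not matter.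

**Furanone.** In 16 the bonds O–C3, C3–C4 and C2–C3 are cut. The ring comes from the hydroxy ynone 14 by amine addition and acid cyclisation, and 14 comes from vinyl iodide 12, alkynol 13 and a one-carbon carbonyl insertion that supplies C3. The Z geometry of C4=C5 is thus carried over from a vinyl iodide and never has to be created next to the furanone.

**C6–C7.** Amide 12 goes back through 11 to the aldol adduct 10, and the C6–C7 bond is cut to imide 5 and the Z-iodoenal 8. An auxiliary-controlled syn-aldol sets C6 and C7 in one step with the O6/C11 syn relationship that the target needs, and the imide carbonyl is C8.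

**Small pieces.** Imide 5 comes from acid 2 (from alcohol 1) and auxiliary 3. Enal 8 comes from 7, made from butynol 6 by trans-hydroalumination and iodination, which fixes the Z geometry.

**Side chain.** Acid 25 comes from epoxy alcohol 24 by oxidation, and 24 from allylic alcohol 23 by asymmetric epoxidation; the E alkene gives the cis-dimethyl epoxide.

## Alternatives that were turned down

**Alternative 1:** Thiolactone closure followed by sulfide contraction.
- Disconnection and key step: C1–C2 of the open 1,3-diketone form of the furanone is cut. In the forward direction the eleven-membered S-(2-oxoalkyl) thioester A2 is treated with base and a phosphine thiophile. The C2 enolate adds to the thioester carbonyl C1, an episulfide forms and loses sulfur, and the ten-membered diketone A1 results.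
- For it: closing a thioester ring is better precedented than any carbon–carbon closure of a ten-membered ring, and the four different protecting groups of A1 are orthogonal.
- Against it: the thioester carbonyl is flanked by the fully substituted C10, so the enolate must attack a neopentyl-like carbon while the ring contracts from eleven to ten members. The enolate is that of a Z-enone carrying a γ-alkoxy group, so isomerisation and vinylogous elimination threaten. C8, C9 and C10 with their stereocentres must be built linearly beforehand. After A1, cyclodehydration to the furanone, three deprotections, lactone oxidation and esterification still remain.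
- Comparison: it is stronger on precedent for the ring closure. The chosen route forms C8–C9 and the ring together, needs no linear C8–C10 synthesis, and reaches the target in three steps after the ring is closed.

**Alternative 2:** Ynol ether photocycloaddition and electrocyclic ring expansion.
- Disconnection and key step: C2–C3 and C4–C5 are cut. Irradiation of the cyclooctenone A4 joins its enone carbons to the tethered propynyl ether, and conrotatory opening of the resulting cyclobutene expands the eight-membered ring to the ten-membered diene A3 (the same compound as 21).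
- For it: the furanone, the diene and the ten-membered ring arise in one operation from an eight-membered ring, with C6, C7, C8 and C10 already in place, and A3 is two steps from the target. On step economy after the key step it is as good as the chosen route, and it is the more elegant skeleton construction.
- Against it: an alkynyl ether of a tertiary alcohol is hard to make and fragments thermally to a ketene. The geometry of C4=C5 is dictated by the ring fusion of the photoadduct and the sense of the conrotatory opening, and cannot be corrected if it comes out E. The α-methylene lactone and the enone are themselves photoactive. A4, with four stereocentres on an eight-membered ring, is a long synthesis of its own.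
- Comparison: the chosen route offers an acyclic precursor whose stereocentres come from an auxiliary, a Z alkene fixed from a vinyl iodide, and a thermal key step.

**Alternative 3:** Ring contraction from thirteen to ten members by [2,3]-Wittig rearrangement.
- Disconnection and key step: C6–C7 is cut. Deprotonation at C6 of the thirteen-membered allylic ether A6 starts a [2,3] shift that forms C6–C7, breaks O–C13 and gives the C11=C13 methylene and the C6 alkoxide of A5 (the same compound as 22).
- For it: one step forms the C6–C7 bond, both stereocentres, the carbinol and the exocyclic methylene, and A5 is one step from the target. On step economy and on the number of features made in the key step it is stronger than the chosen route. The ether ring is also easy to close.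
- Against it: the base must remove the C6 proton in a molecule that has more acidic sites (the γ-position of the butenolide at C8, the C13 protons) and a base-sensitive dienone. C6 and C7 are set only by the conformation of a large ring. The C6 alkoxide formed sits one ring away from the lactone carbonyl and can translactonise to the 6,12-olide.
- Comparison: the chosen route sets C6 and C7 with an auxiliary and never exposes the assembled system to strong base.

Key step: step 13

Assumption: in step 11 the enantiomer of the dipeptide ligand is chosen to favour the face that gives the (1R,5S)-bicycle.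

## Route

Step 1
Reactants: 1 3-bromobut-3-en-1-ol
Product: 2 3-bromobut-3-enoic acid
Conditions: TEMPO (cat.), PhI(OAc)2, MeCN/H2O, rt
Reagents that add atoms: water, O
Why: Oxoammonium oxidation of the primary alcohol through the aldehyde hydrate to the acid; the near-neutral conditions leave the bromoalkene and the β,γ-unsaturation in place.

Step 2
Reactants: 2 3-bromobut-3-enoic acid; 3 (4S)-4-benzyl-1,3-oxazolidin-2-one
Product: 5 (4S)-4-benzyl-3-(3-bromobut-3-enoyl)-1,3-oxazolidin-2-one, via mixed pivalic anhydride 4 (not isolated)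
Conditions: Me3CCOCl, Et3N, THF, −20 °C; then 3, LiCl, −20 °C → rt
Reagents that add atoms: none
Why: N-Acylation of the oxazolidinone through a mixed anhydride with LiCl activation; the small base load keeps the double bond out of conjugation.

Step 3
Reactants: 6 but-2-yn-1-ol
Product: 7 (2Z)-3-iodobut-2-en-1-ol
Conditions: NaAlH2(OCH2CH2OMe)2, THF, 0 °C → rt; then I2, −78 → 0 °C
Reagents that add atoms: iodine, II
Why: Alkoxide-directed trans-hydroalumination puts aluminium on C3 cis to the carbinol carbon, and iodinolysis with retention gives the Z-iodoalkene.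

Step 4
Reactants: 7 (2Z)-3-iodobut-2-en-1-ol
Product: 8 (2Z)-3-iodobut-2-enal
Conditions: MnO2, CH2Cl2, rt
Reagents that add atoms: none
Why: Allylic oxidation under neutral heterogeneous conditions; the enal is filtered and used at once because β-iodoenals isomerise on standing.

Step 5
Reactants: 5 (4S)-4-benzyl-3-(3-bromobut-3-enoyl)-1,3-oxazolidin-2-one; 8 (2Z)-3-iodobut-2-enal
Product: 10 (4S)-4-benzyl-3-[(2S,3S,4Z)-2-(1-bromoethenyl)-3-hydroxy-5-iodohex-4-enoyl]-1,3-oxazolidin-2-one, via dibutylboron enolate 9 (not isolated)
Conditions: n-Bu2BOTf, Et3N, CH2Cl2, −78 → 0 °C; 8, −78 → −20 °C; then pH 7 buffer, MeOH, H2O2, 0 °C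
Reagents that add atoms: none
Why: Evans syn-aldol reaction: the Z-boron enolate reacts at its α-carbon through a closed chair transition state on the face away from the benzyl group, which sets C7 and C6 together (2S,3S in 10, the spatial arrangement of 7R,6R in the target); the cyclic boron aldol of a β,γ-unsaturated imide should give α-attack, not γ-attack.

Step 6
Reactants: 10 (4S)-4-benzyl-3-[(2S,3S,4Z)-2-(1-bromoethenyl)-3-hydroxy-5-iodohex-4-enoyl]-1,3-oxazolidin-2-one
Product: 11 (2S,3S,4Z)-2-(1-bromoethenyl)-3-hydroxy-5-iodo-N-methoxy-N-methylhex-4-enamide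
Conditions: MeNH(OMe)·HCl, Me3Al, CH2Cl2, 0 °C → rt
Reagents that add atoms: N,O-dimethylhydroxylamine hydrochloride, CNOC.Cl
Why: Aluminium amide transamidation; chelation by the free β-hydroxyl directs attack to the exocyclic carbonyl, so the auxiliary is released without touching C7.

Step 7
Reactants: 11 (2S,3S,4Z)-2-(1-bromoethenyl)-3-hydroxy-5-iodo-N-methoxy-N-methylhex-4-enamide
Product: 12 (2S,3S,4Z)-2-(1-bromoethenyl)-3-{[tert-butyl(dimethyl)silyl]oxy}-5-iodo-N-methoxy-N-methylhex-4-enamide
Conditions: TBSOTf, 2,6-lutidine, CH2Cl2, −78 → 0 °C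
Reagents that add atoms: tert-butyldimethylsilyl trifluoromethanesulfonate, CC(C)(C)[Si](C)(C)OS(=O)(=O)C(F)(F)F
Why: Silylation of the secondary allylic alcohol; the silyl ether does not chelate in step 13 and is kept until step 15.

Step 8
Reactants: 12 (2S,3S,4Z)-2-(1-bromoethenyl)-3-{[tert-butyl(dimethyl)silyl]oxy}-5-iodo-N-methoxy-N-methylhex-4-enamide; 13 but-3-yn-2-ol (racemic)
Product: 14 (2S,3R,4Z)-2-(1-bromoethenyl)-3-{[tert-butyl(dimethyl)silyl]oxy}-9-hydroxy-N-methoxy-N,5-dimethyl-6-oxodec-4-en-7-ynamide (both C9 epimers)
Conditions: PdCl2(PPh3)2 (5 mol %), CO (1 atm), Et3N, THF, rt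
Reagents that add atoms: carbon monoxide, [C-]#[O+]
Why: Carbonylative Sonogashira coupling: oxidative addition takes the C–I bond in preference to the C–Br bond, CO insertion and alkynylation give the ynone with retention of the Z geometry, and copper is left out to slow the direct coupling; the inserted carbon is C3.

Step 9
Reactants: 14 (2S,3R,4Z)-2-(1-bromoethenyl)-3-{[tert-butyl(dimethyl)silyl]oxy}-9-hydroxy-N-methoxy-N,5-dimethyl-6-oxodec-4-en-7-ynamide
Product: 16 (2S,3R,4Z)-2-(1-bromoethenyl)-3-{[tert-butyl(dimethyl)silyl]oxy}-N-methoxy-N-methyl-5-(5-methyl-4-oxo-4,5-dihydrofuran-2-yl)hex-4-enamide (both epimers at the furanone CH), via diethylamino enone 15 (not isolated)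
Conditions: Et2NH, EtOH, 0 °C → rt; then AcOH, H2O, rt
Reagents that add atoms: water, O
Why: Conjugate addition of the amine to the ynone at the carbon remote from the ketone gives a vinylogous amide; in aqueous acid the C10 hydroxyl closes onto the C3 carbonyl and loss of water and amine gives the 3(2H)-furanone (the classical 4-hydroxy-2-ynone route). The C10 epimers converge in step 10.

Step 10
Reactants: 16 (2S,3R,4Z)-2-(1-bromoethenyl)-3-{[tert-butyl(dimethyl)silyl]oxy}-N-methoxy-N-methyl-5-(5-methyl-4-oxo-4,5-dihydrofuran-2-yl)hex-4-enamide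
Product: 17 (2S,3R,4Z)-2-(1-bromoethenyl)-3-{[tert-butyl(dimethyl)silyl]oxy}-5-(4-{[tert-butyl(dimethyl)silyl]oxy}-5-methylfuran-2-yl)-N-methoxy-N-methylhex-4-enamide
Conditions: TBSOTf, Et3N, CH2Cl2, 0 °C
Reagents that add atoms: tert-butyldimethylsilyl trifluoromethanesulfonate, CC(C)(C)[Si](C)(C)OS(=O)(=O)C(F)(F)F
Why: Soft enolisation and O-silylation, driven by formation of the aromatic 3-siloxyfuran; C10 becomes planar.

Step 11
Reactants: 17 (2S,3R,4Z)-2-(1-bromoethenyl)-3-{[tert-butyl(dimethyl)silyl]oxy}-5-(4-{[tert-butyl(dimethyl)silyl]oxy}-5-methylfuran-2-yl)-N-methoxy-N-methylhex-4-enamide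
Product: 18 (2S,3R,4Z)-2-(1-bromoethenyl)-3-{[tert-butyl(dimethyl)silyl]oxy}-5-[(1R,5S)-5-{[tert-butyl(dimethyl)silyl]oxy}-1-methyl-2-oxabicyclo[3.1.0]hex-3-en-3-yl]-N-methoxy-N-methylhex-4-enamide
Conditions: Et2Zn, CH2I2, N-Boc-valylproline methyl ester (residues of like configuration) in the antipode that leads to the (1R,5S)-bicycle, CH2Cl2, −40 → −20 °C
Reagents that add atoms: diiodomethane, ICI
Why: Proposed new method: the CH2 transfer is the Furukawa variant of the Simmons–Smith reaction on a silyl enol ether, and the siloxy-bearing double bond of a 3-siloxyfuran (here C10=C1) is known to react as a silyl enol ether with electrophiles, so the electrophilic zinc carbenoid should take this bond before C4=C5 or the deactivated bromoalkene; what has not been shown is face control by a chiral dipeptide–zinc carbenoid on a tetrasubstituted enol ether held in a furan ring. Addition is cis, so C1 and C10 are set together and the ligand only has to choose the face (10R, 1S in ring numbering). The closest known reaction type is the dipeptide-controlled asymmetric Simmons–Smith cyclopropanation of acyclic aryl silyl enol ethers.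

Step 12
Reactants: 18 (2S,3R,4Z)-2-(1-bromoethenyl)-3-{[tert-butyl(dimethyl)silyl]oxy}-5-[(1R,5S)-5-{[tert-butyl(dimethyl)silyl]oxy}-1-methyl-2-oxabicyclo[3.1.0]hex-3-en-3-yl]-N-methoxy-N-methylhex-4-enamide
Product: 19 (2S,3R,4Z)-2-(1-bromoethenyl)-3-{[tert-butyl(dimethyl)silyl]oxy}-5-[(1R,5S)-5-{[tert-butyl(dimethyl)silyl]oxy}-1-methyl-2-oxabicyclo[3.1.0]hex-3-en-3-yl]hex-4-enal
Conditions: i-Bu2AlH, THF, −78 °C; aq. KNaC4H4O6 (potassium sodium tartrate)
Reagents that add atoms: none
Why: Hydride addition to the N-methoxy-N-methylamide gives a chelated hemiaminal that releases the aldehyde only on work-up, so there is no over-reduction; the basic, non-oxidising conditions spare the siloxycyclopropane and the dienol ether. The aldehyde is used at once to protect the C7 configuration.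

Step 13
Reactants: 19 (2S,3R,4Z)-2-(1-bromoethenyl)-3-{[tert-butyl(dimethyl)silyl]oxy}-5-[(1R,5S)-5-{[tert-butyl(dimethyl)silyl]oxy}-1-methyl-2-oxabicyclo[3.1.0]hex-3-en-3-yl]hex-4-enal
Product: 20 (2Z,4R,5R,6S,8R)-5-(1-bromoethenyl)-4-{[tert-butyl(dimethyl)silyl]oxy}-6-hydroxy-2,8-dimethyl-11-oxabicyclo[6.2.1]undeca-1(10),2-dien-9-one (target numbering: 6R,7R,8S,10R)
Conditions: TiCl4 (1.2 equiv), 2,6-di-tert-butyl-4-methylpyridine (0.2 equiv), CH2Cl2, −78 °C, slow addition of 19 to a final 2 mM; aq. NaHCO3
Reagents that add atoms: none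
Why: Proposed new method: TiCl4 binds the aldehyde oxygen and C8 is attacked by C9, the methylene carbon of the siloxycyclopropane; the C1–C9 bond breaks as positive charge builds at C1, where it is taken up by the siloxy oxygen and, through C2=C3, by the ring oxygen, and chloride then takes the silyl group so that the C1 ketone of the furanone appears. The closest known reaction types are the TiCl4-mediated homoaldol additions of 1-alkoxy-1-siloxycyclopropanes (titanium ester homoenolates) to aldehydes and the Lewis-acid ring-opening aldol reactions of 2-siloxycyclopropanecarboxylates; electronically the cyclopropane is the homologue of the terminal alkene of a 1-alkoxy-3-siloxydiene, which reacts with activated aldehydes at that terminus. One ring is closed, the ten-membered carbocycle (nine-membered if counted through the ring oxygen), in exo-trig mode at the aldehyde carbon; release of the cyclopropane strain and formation of the vinylogous ester pay for the medium-ring strain. The new stereocentre C8 is controlled by C7: the silyl ether at O6 does not chelate, and C9 should add to the carbonyl face anti to the C6 branch, which is the large α-substituent because it is part of the forming ring (Felkin–Anh-type approach); this places O8 syn to the bromovinyl group, the 8S arrangement of the trans-lactone. Two selectivities are needed: cleavage of C1–C9 and not of C9–C10, secured because only the former leaves a cation with two oxygen donors and ends irreversibly in a neutral ketone; and attack by C9 and not by the enol-ether carbon C2, which rests on the same double stabilisation and strain release, whereas attack by C2 would give a seven-membered ring with one donor and no exit by silyl loss. Slow addition to TiCl4 keeps the concentration low and lets each molecule be complexed at the aldehyde at once, before a titanium homoenolate (which could expel the ring oxygen by β-elimination) can form, and the hindered pyridine takes up adventitious HCl that would protonate the dienol ether.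

Step 14
Reactants: 20 (2Z,4R,5R,6S,8R)-5-(1-bromoethenyl)-4-{[tert-butyl(dimethyl)silyl]oxy}-6-hydroxy-2,8-dimethyl-11-oxabicyclo[6.2.1]undeca-1(10),2-dien-9-one
Product: 21 (6R,7R,8S,10R)-6-{[tert-butyl(dimethyl)silyl]oxy}-3,10-epoxy-1-oxogermacra-2,4(Z),11(13)-trien-12,8-olide
Conditions: Pd(PPh3)4 (10 mol %), CO (1 atm), K2CO3, MeCN, 60 °C
Reagents that add atoms: carbon monoxide, [C-]#[O+]
Why: Palladium-catalysed carbonylative lactonisation of a 3-bromohomoallylic alcohol: oxidative addition into the vinyl bromide, CO insertion and capture of the acylpalladium by the C8 hydroxyl give the α-methylene lactone. C7 and C8 are not touched, so the lactone is trans-fused.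

Step 15
Reactants: 21 (6R,7R,8S,10R)-6-{[tert-butyl(dimethyl)silyl]oxy}-3,10-epoxy-1-oxogermacra-2,4(Z),11(13)-trien-12,8-olide
Product: 22 (6R,7S,8S,10R)-6-hydroxy-3,10-epoxy-1-oxogermacra-2,4(Z),11(13)-trien-12,8-olide
Conditions: HF·pyridine, pyridine, THF, 0 °C → rt
Reagents that add atoms: none
Why: Fluoride cleavage of the silyl ether under buffered acidic conditions; basic fluoride sources, which add to the methylene lactone, are avoided. The descriptor at C7 changes only because of the priority rules.

Step 16
Reactants: 23 (2E)-2-methylbut-2-en-1-ol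
Product: 24 [(2R,3R)-2,3-dimethyloxiran-2-yl]methanol
Conditions: Ti(OiPr)4 (10 mol %), D-(−)-diisopropyl tartrate (12 mol %), t-BuOOH, 4 Å molecular sieves, CH2Cl2, −20 °C
Reagents that add atoms: tert-butyl hydroperoxide, CC(C)(C)OO
Why: Sharpless asymmetric epoxidation; the D-(−)-tartrate delivers oxygen to the face that gives the (2R,3R)-epoxy alcohol, and syn addition to the E alkene keeps the two methyl groups cis.

Step 17
Reactants: 24 [(2R,3R)-2,3-dimethyloxiran-2-yl]methanol
Product: 25 (2S,3R)-2,3-dimethyloxirane-2-carboxylic acid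
Conditions: TEMPO (cat.), PhI(OAc)2, MeCN/H2O, rt
Reagents that add atoms: water, O
Why: Oxoammonium oxidation of the primary alcohol to the acid without opening the epoxide; C2 changes from R to S only because the carboxyl group outranks C3.

Step 18
Reactants: 22 (6R,7S,8S,10R)-6-hydroxy-3,10-epoxy-1-oxogermacra-2,4(Z),11(13)-trien-12,8-olide; 25 (2S,3R)-2,3-dimethyloxirane-2-carboxylic acid
Product: 27 (6R,7R,8S,10R)-6-{[(2S,3R)-2,3-dimethyloxiran-2-yl]carbonyloxy}-3,10-epoxy-1-oxogermacra-2,4(Z),11(13)-trien-12,8-olide (CNP0258430.2), via mixed trichlorobenzoic anhydride 26 (not isolated)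
Conditions: 2,4,6-Cl3C6H2COCl, Et3N, THF, rt; then 22, DMAP, toluene, rt
Reagents that add atoms: none
Why: Yamaguchi esterification: DMAP attacks the mixed anhydride at the less hindered acyl carbon and the acylpyridinium acylates the hindered C6 hydroxyl with retention at C6; nothing basic enough to open the lactone or the epoxide is present.

## Compound list

1 | 3-bromobut-3-en-1-ol | C=C(Br)CCO | starting material
2 | 3-bromobut-3-enoic acid | C=C(Br)CC(=O)O | intermediate
3 | (4S)-4-benzyl-1,3-oxazolidin-2-one | O=C1N[C@@H](Cc2ccccc2)CO1 | starting material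
4 | 3-bromobut-3-enoic 2,2-dimethylpropanoic anhydride | C=C(Br)CC(=O)OC(=O)C(C)(C)C | intermediate (not isolated)
5 | (4S)-4-benzyl-3-(3-bromobut-3-enoyl)-1,3-oxazolidin-2-one | C=C(Br)CC(=O)N1C(=O)OC[C@@H]1Cc1ccccc1 | intermediate
6 | but-2-yn-1-ol | CC#CCO | starting material
7 | (2Z)-3-iodobut-2-en-1-ol | OC/C=C(C)\I | intermediate
8 | (2Z)-3-iodobut-2-enal | O=C/C=C(C)\I | intermediate
9 | dibutylboron (Z)-enolate of 5 | C=C(Br)/C=C(/N1C(=O)OC[C@@H]1Cc1ccccc1)OB(CCCC)CCCC | intermediate (not isolated)
10 | (4S)-4-benzyl-3-[(2S,3S,4Z)-2-(1-bromoethenyl)-3-hydroxy-5-iodohex-4-enoyl]-1,3-oxazolidin-2-one | I/C(C)=C\[C@@H](O)[C@H](C(Br)=C)C(=O)N1C(=O)OC[C@@H]1Cc1ccccc1 | intermediate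
11 | (2S,3S,4Z)-2-(1-bromoethenyl)-3-hydroxy-5-iodo-N-methoxy-N-methylhex-4-enamide | I/C(C)=C\[C@@H](O)[C@H](C(Br)=C)C(=O)N(C)OC | intermediate
12 | (2S,3S,4Z)-2-(1-bromoethenyl)-3-{[tert-butyl(dimethyl)silyl]oxy}-5-iodo-N-methoxy-N-methylhex-4-enamide | I/C(C)=C\[C@@H](O[Si](C)(C)C(C)(C)C)[C@H](C(Br)=C)C(=O)N(C)OC | intermediate
13 | but-3-yn-2-ol (racemic) | CC(O)C#C | starting material
14 | (2S,3R,4Z)-2-(1-bromoethenyl)-3-{[tert-butyl(dimethyl)silyl]oxy}-9-hydroxy-N-methoxy-N,5-dimethyl-6-oxodec-4-en-7-ynamide (C9 epimers) | CC(O)C#CC(=O)/C(C)=C\[C@@H](O[Si](C)(C)C(C)(C)C)[C@H](C(Br)=C)C(=O)N(C)OC | intermediate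
15 | (2S,3R,4Z)-2-(1-bromoethenyl)-3-{[tert-butyl(dimethyl)silyl]oxy}-8-(diethylamino)-9-hydroxy-N-methoxy-N,5-dimethyl-6-oxodeca-4,7-dienamide | CCN(CC)C(=CC(=O)/C(C)=C\[C@@H](O[Si](C)(C)C(C)(C)C)[C@H](C(Br)=C)C(=O)N(C)OC)C(C)O | intermediate (not isolated)
16 | (2S,3R,4Z)-2-(1-bromoethenyl)-3-{[tert-butyl(dimethyl)silyl]oxy}-N-methoxy-N-methyl-5-(5-methyl-4-oxo-4,5-dihydrofuran-2-yl)hex-4-enamide (epimers at the furanone CH) | CC1OC(=CC1=O)/C(C)=C\[C@@H](O[Si](C)(C)C(C)(C)C)[C@H](C(Br)=C)C(=O)N(C)OC | intermediate
17 | (2S,3R,4Z)-2-(1-bromoethenyl)-3-{[tert-butyl(dimethyl)silyl]oxy}-5-(4-{[tert-butyl(dimethyl)silyl]oxy}-5-methylfuran-2-yl)-N-methoxy-N-methylhex-4-enamide | Cc1oc(/C(C)=C\[C@@H](O[Si](C)(C)C(C)(C)C)[C@H](C(Br)=C)C(=O)N(C)OC)cc1O[Si](C)(C)C(C)(C)C | intermediate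
18 | (2S,3R,4Z)-2-(1-bromoethenyl)-3-{[tert-butyl(dimethyl)silyl]oxy}-5-[(1R,5S)-5-{[tert-butyl(dimethyl)silyl]oxy}-1-methyl-2-oxabicyclo[3.1.0]hex-3-en-3-yl]-N-methoxy-N-methylhex-4-enamide | C[C@@]12C[C@]1(O[Si](C)(C)C(C)(C)C)C=C(O2)/C(C)=C\[C@@H](O[Si](C)(C)C(C)(C)C)[C@H](C(Br)=C)C(=O)N(C)OC | intermediate
19 | (2S,3R,4Z)-2-(1-bromoethenyl)-3-{[tert-butyl(dimethyl)silyl]oxy}-5-[(1R,5S)-5-{[tert-butyl(dimethyl)silyl]oxy}-1-methyl-2-oxabicyclo[3.1.0]hex-3-en-3-yl]hex-4-enal (key-step precursor) | C[C@@]12C[C@]1(O[Si](C)(C)C(C)(C)C)C=C(O2)/C(C)=C\[C@@H](O[Si](C)(C)C(C)(C)C)[C@H](C(Br)=C)C=O | intermediate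
20 | (2Z,4R,5R,6S,8R)-5-(1-bromoethenyl)-4-{[tert-butyl(dimethyl)silyl]oxy}-6-hydroxy-2,8-dimethyl-11-oxabicyclo[6.2.1]undeca-1(10),2-dien-9-one (key-step product) | C=C(Br)[C@@H]1[C@@H](O)C[C@@]2(C)OC(=CC2=O)/C(C)=C\[C@H]1O[Si](C)(C)C(C)(C)C | intermediate
21 | (6R,7R,8S,10R)-6-{[tert-butyl(dimethyl)silyl]oxy}-3,10-epoxy-1-oxogermacra-2,4(Z),11(13)-trien-12,8-olide | C=C1C(=O)O[C@H]2C[C@@]3(C)OC(=CC3=O)/C(C)=C\[C@@H](O[Si](C)(C)C(C)(C)C)[C@H]12 | intermediate
22 | (6R,7S,8S,10R)-6-hydroxy-3,10-epoxy-1-oxogermacra-2,4(Z),11(13)-trien-12,8-olide | C=C1C(=O)O[C@H]2C[C@@]3(C)OC(=CC3=O)/C(C)=C\[C@@H](O)[C@H]12 | intermediate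
23 | (2E)-2-methylbut-2-en-1-ol | C/C=C(\C)CO | starting material
24 | [(2R,3R)-2,3-dimethyloxiran-2-yl]methanol | OC[C@@]1(C)O[C@@H]1C | intermediate
25 | (2S,3R)-2,3-dimethyloxirane-2-carboxylic acid | O=C(O)[C@@]1(C)O[C@@H]1C | intermediate
26 | (2S,3R)-2,3-dimethyloxirane-2-carboxylic 2,4,6-trichlorobenzoic anhydride | O=C(OC(=O)[C@@]1(C)O[C@@H]1C)c1c(Cl)cc(Cl)cc1Cl | intermediate (not isolated)
27 | (6R,7R,8S,10R)-6-{[(2S,3R)-2,3-dimethyloxiran-2-yl]carbonyloxy}-3,10-epoxy-1-oxogermacra-2,4(Z),11(13)-trien-12,8-olide (CNP0258430.2) | C=C1C(=O)O[C@H]2C[C@@]3(C)OC(=CC3=O)/C(C)=C\[C@@H](OC(=O)[C@@]3(C)O[C@@H]3C)[C@H]12 | target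

## Step count and least certain steps

Total step count: 18. Longest linear sequence: 14 steps (steps 1, 2, 5–15 and 18; the branch from 6 through steps 3 and 4 is equally long).

**Step 13 (key step, proposed new method).**
- Most likely failure: no macrocycle forms, because the TiCl4-bound aldehyde is attacked by the enol-ether carbon C2 (seven-membered Prins-type closure), or because the dienol ether and the allylic silyl ether are ionised before C9 reaches C8. The entropic preference for the smaller ring works against the electronic preference for C9.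
- Fallback (known chemistry, ring closed at C9–C10 instead of C8–C9): it sets out from furanone amide 16 and returns at 20. Chloromethyllithium made in the flask (ICH2Cl, MeLi·LiBr, THF, −78 °C, in excess to allow for the acidic furanone C–H) converts the N-methoxy-N-methylamide into (3S,4R,5Z)-3-(1-bromoethenyl)-4-{[tert-butyl(dimethyl)silyl]oxy}-1-chloro-6-(5-methyl-4-oxo-4,5-dihydrofuran-2-yl)hept-5-en-2-one F1. With Cs2CO3 and NaI in MeCN at high dilution the furanone enolate is C-alkylated at C10 by the halomethyl ketone (Finkelstein-assisted intramolecular enolate alkylation), giving (2Z,4R,5S,8R)-5-(1-bromoethenyl)-4-{[tert-butyl(dimethyl)silyl]oxy}-2,8-dimethyl-11-oxabicyclo[6.2.1]undeca-1(10),2-diene-6,9-dione F2, with C10 set under control of the ring. Corey–Bakshi–Shibata reduction of the C8 ketone (the furanone carbonyl is a vinylogous ester and should be left), with the oxazaborolidine enantiomer that gives 8S, leads to 20.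
- Weak points of the fallback: O- versus C-alkylation, the C10 configuration and base-sensitivity at C7, which is why it is not the main route. The same ketone is also the point at which a wrong configuration at C8 could be corrected, by oxidation of the alcohol and the same reduction.

**Step 11 (proposed new method).**
- Most likely failure: poor facial selectivity, because the enol ether is tetrasubstituted, sits in a furan ring and has no directing group near C10; some carbenoid may also go to C4=C5.
- Fallback (known chemistry, separation in place of induction): it sets out from 17 and returns at 18. The ligand-free Furukawa carbenoid (Et2Zn, CH2I2, CH2Cl2, −20 °C) gives 18 together with its stereoisomer (2S,3R,4Z)-2-(1-bromoethenyl)-3-{[tert-butyl(dimethyl)silyl]oxy}-5-[(1S,5R)-5-{[tert-butyl(dimethyl)silyl]oxy}-1-methyl-2-oxabicyclo[3.1.0]hex-3-en-3-yl]-N-methoxy-N-methylhex-4-enamide F3. Because of C6 and C7 the two are diastereomers and are separated by chromatography on base-washed silica, so C10 is secured by separation and not by the reagent.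

**Step 5.**
- Most likely failure: Z to E isomerisation of the β-iodoenal 8 before or during the aldol (addition–elimination at the iodo-bearing carbon), giving the E-iodoalkene.
- Fallback (alkene geometry made after the aldol): it sets out from 5 and 6 and returns at 10. MnO2 oxidation of 6 gives but-2-ynal F4. The same boron aldol with 5 gives (4S)-4-benzyl-3-[(2S,3S)-2-(1-bromoethenyl)-3-hydroxyhex-4-ynoyl]-1,3-oxazolidin-2-one F5. Hydroxyl-directed trans-hydrosilylation ([Cp*Ru(MeCN)3]PF6, BnMe2SiH, CH2Cl2) places silicon on the distal alkyne carbon cis to C6 and gives (4S)-4-benzyl-3-[(2S,3R,4Z)-5-[benzyl(dimethyl)silyl]-2-(1-bromoethenyl)-3-hydroxyhex-4-enoyl]-1,3-oxazolidin-2-one F6. Iododesilylation with N-iodosuccinimide in (CF3)2CHOH proceeds with retention and gives 10.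

**Step 8.**
- Most likely failure: direct alkynylation without CO insertion at the hindered iodide, giving an enyne that lacks C3.
- Fallback (insertion and alkynylation separated): it sets out from 12 and returns at 14. Hydroxycarbonylation (Pd(OAc)2, PPh3, CO, H2O, Et3N, DMF) gives (2Z,4R,5S)-5-(1-bromoethenyl)-4-{[tert-butyl(dimethyl)silyl]oxy}-6-[methoxy(methyl)amino]-2-methyl-6-oxohex-2-enoic acid F7. 1-Chloro-N,N,2-trimethylprop-1-en-1-amine converts it under neutral conditions into the acid chloride F8, and acyl Sonogashira coupling with 13 (PdCl2(PPh3)2, CuI, Et3N) gives 14.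

**Step 14.**
- Most likely failure: slow capture of the acylpalladium by the hindered C8 hydroxyl inside the ring, so that the intermediate is reduced or decomposes.
- Fallback (capture by solvent, then lactonisation): it sets out from 20 and returns at 21. Methoxycarbonylation (PdCl2(PPh3)2, CO, MeOH, Et3N) gives methyl 2-[(2Z,4R,5R,6S,8R)-4-{[tert-butyl(dimethyl)silyl]oxy}-6-hydroxy-2,8-dimethyl-9-oxo-11-oxabicyclo[6.2.1]undeca-1(10),2-dien-5-yl]prop-2-enoate F9, which is lactonised with pyridinium p-toluenesulfonate in warm toluene to 21.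

## Further compounds

F1 | step 13 | (3S,4R,5Z)-3-(1-bromoethenyl)-4-{[tert-butyl(dimethyl)silyl]oxy}-1-chloro-6-(5-methyl-4-oxo-4,5-dihydrofuran-2-yl)hept-5-en-2-one | CC1OC(=CC1=O)/C(C)=C\[C@@H](O[Si](C)(C)C(C)(C)C)[C@H](C(Br)=C)C(=O)CCl
F2 | step 13 | (2Z,4R,5S,8R)-5-(1-bromoethenyl)-4-{[tert-butyl(dimethyl)silyl]oxy}-2,8-dimethyl-11-oxabicyclo[6.2.1]undeca-1(10),2-diene-6,9-dione | C=C(Br)[C@@H]1C(=O)C[C@@]2(C)OC(=CC2=O)/C(C)=C\[C@H]1O[Si](C)(C)C(C)(C)C
F3 | step 11 | (2S,3R,4Z)-2-(1-bromoethenyl)-3-{[tert-butyl(dimethyl)silyl]oxy}-5-[(1S,5R)-5-{[tert-butyl(dimethyl)silyl]oxy}-1-methyl-2-oxabicyclo[3.1.0]hex-3-en-3-yl]-N-methoxy-N-methylhex-4-enamide | C[C@]12C[C@@]1(O[Si](C)(C)C(C)(C)C)C=C(O2)/C(C)=C\[C@@H](O[Si](C)(C)C(C)(C)C)[C@H](C(Br)=C)C(=O)N(C)OC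
F4 | step 5 | but-2-ynal | CC#CC=O
F5 | step 5 | (4S)-4-benzyl-3-[(2S,3S)-2-(1-bromoethenyl)-3-hydroxyhex-4-ynoyl]-1,3-oxazolidin-2-one | CC#C[C@@H](O)[C@H](C(Br)=C)C(=O)N1C(=O)OC[C@@H]1Cc1ccccc1
F6 | step 5 | (4S)-4-benzyl-3-[(2S,3R,4Z)-5-[benzyl(dimethyl)silyl]-2-(1-bromoethenyl)-3-hydroxyhex-4-enoyl]-1,3-oxazolidin-2-one | C[Si](C)(Cc1ccccc1)/C(C)=C\[C@@H](O)[C@H](C(Br)=C)C(=O)N1C(=O)OC[C@@H]1Cc1ccccc1
F7 | step 8 | (2Z,4R,5S)-5-(1-bromoethenyl)-4-{[tert-butyl(dimethyl)silyl]oxy}-6-[methoxy(methyl)amino]-2-methyl-6-oxohex-2-enoic acid | OC(=O)/C(C)=C\[C@@H](O[Si](C)(C)C(C)(C)C)[C@H](C(Br)=C)C(=O)N(C)OC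
F8 | step 8 | (2Z,4R,5S)-5-(1-bromoethenyl)-4-{[tert-butyl(dimethyl)silyl]oxy}-6-[methoxy(methyl)amino]-2-methyl-6-oxohex-2-enoyl chloride | ClC(=O)/C(C)=C\[C@@H](O[Si](C)(C)C(C)(C)C)[C@H](C(Br)=C)C(=O)N(C)OC
F9 | step 14 | methyl 2-[(2Z,4R,5R,6S,8R)-4-{[tert-butyl(dimethyl)silyl]oxy}-6-hydroxy-2,8-dimethyl-9-oxo-11-oxabicyclo[6.2.1]undeca-1(10),2-dien-5-yl]prop-2-enoate | C=C(C(=O)OC)[C@@H]1[C@@H](O)C[C@@]2(C)OC(=CC2=O)/C(C)=C\[C@H]1O[Si](C)(C)C(C)(C)C
A1 | alternative 1 | ten-membered 1,3-diketone (product of the sulfide contraction) | C=C(CO[Si](C)(C)C(C)(C)C)[C@@H]1[C@@H](O[Si](C)(C)C(C)(C)C)C[C@@](C)(O[Si](CC)(CC)CC)C(=O)CC(=O)/C(C)=C\[C@H]1OCc2ccc(OC)cc2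
A2 | alternative 1 | eleven-membered S-(2-oxoalkyl) thioester | C=C(CO[Si](C)(C)C(C)(C)C)[C@@H]1[C@@H](O[Si](C)(C)C(C)(C)C)C[C@@](C)(O[Si](CC)(CC)CC)C(=O)SCC(=O)/C(C)=C\[C@H]1OCc2ccc(OC)cc2
A3 | alternative 2 | 6-O-TBS furanone germacranolide core (identical with 21) | C=C1C(=O)O[C@H]2C[C@@]3(C)OC(=CC3=O)/C(C)=C\[C@@H](O[Si](C)(C)C(C)(C)C)[C@H]12
A4 | alternative 2 | lactone-fused cyclooctenone carrying the prop-1-ynyl ether at C10 | C=C1C(=O)O[C@H]2C[C@@](C)(OC#CC)C(=O)/C=C\[C@@H](O[Si](C)(C)C(C)(C)C)[C@H]12
A5 | alternative 3 | 6-hydroxy core (identical with 22) | C=C1C(=O)O[C@H]2C[C@@]3(C)OC(=CC3=O)/C(C)=C\[C@@H](O)[C@H]12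
A6 | alternative 3 | thirteen-membered allylic ether with the butenolide C7=C11 | O=C1O[C@H]2C[C@@]3(C)OC(=CC3=O)/C(C)=C\COCC1=C2
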